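Ring names: flavanone = ring A (C4a–C8a), ring C (O1–C4), ring B (4-hydroxyphenyl). Flavone = ring D (benzo), ring E (pyranone), ring F (catechol).
Retrosynthesis: the seven benzylic ethers are put on first. Ring C is then cut at O1–C2 and C4–C4a in one stroke, giving biaryl phenol 11 and cinnamoyl chloride 13. Phenol 11 is cut at the C6(ring A)–ring F bond, and the flavone at its aldol and O–C2 bonds.
Forward: rings D, E and F are made first (Claisen–Schmidt, oxidative cyclisation). Ring A is joined to ring F by Suzuki–Miyaura coupling, ring C carrying ring B is closed last, and hydrogenolysis ends the route.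
Enabling feature: C8a (bearing O1) is para to C6 (bearing ring F), so 11 is a 4-aryl-3,5-dialkoxyphenol with a local twofold axis O1–C8a···C6. Its two ortho C–H carbons (future C4a and C8) are equivalent, each is ortho/ortho/para to three oxygens, the para carbon is blocked, and only O1 is free.
Consequence: O1/C4a act as a 1,3-O,C-bisnucleophile at an unfunctionalised C–H toward the cinnamoyl C2/C4 1,3-biselectrophile, and only the 6-aryl constitution can form.
Stereochemistry: C2 is the only stereocentre. It is set as R in the key step by a bifunctional cinchona thiourea and kept by a base-free end game.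

Key step: step 9

Assumption 1: the ring A–ring F biaryl axis carries no descriptor in the target, so it is treated as stereochemically undefined and rotamers of 14, 15 and 16 are carried together.
Assumption 2: the quinine-series thiourea is taken to deliver the 2R configuration; if the sense is opposite, the pseudoenantiomeric quinidine-series catalyst is used with no other change.

Step 1
Reactants: 1 3,4-bis(benzyloxy)benzaldehyde
Product: 2 4,5-bis(benzyloxy)-2-bromobenzaldehyde
Conditions: Br2, NaOAc, AcOH, rt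
Reagents that add atoms: bromine BrBr
Why: Electrophilic aromatic bromination should go para to the C3 ether (C6 of 1), the activated position that is least hindered, as in the bromination of veratraldehyde, and acetate buffers the acid so the benzyl ethers survive.

Step 2
Reactants: 2 4,5-bis(benzyloxy)-2-bromobenzaldehyde; 3 1-[2,4-bis(benzyloxy)-6-hydroxyphenyl]ethan-1-one
Product: 4 (E)-1-[2,4-bis(benzyloxy)-6-hydroxyphenyl]-3-[4,5-bis(benzyloxy)-2-bromophenyl]prop-2-en-1-one
Conditions: KOH, EtOH/THF, rt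
Reagents that add atoms: none
Why: Claisen–Schmidt condensation of the methyl ketone enolate with the non-enolisable aldehyde, followed by E1cB loss of water, should give the conjugated E-enone.

Step 3
Reactants: 4 (E)-1-[2,4-bis(benzyloxy)-6-hydroxyphenyl]-3-[4,5-bis(benzyloxy)-2-bromophenyl]prop-2-en-1-one
Product: 5 5,7-bis(benzyloxy)-2-[4,5-bis(benzyloxy)-2-bromophenyl]-4H-chromen-4-one
Conditions: I2 (10 mol%), DMSO, 130 °C
Reagents that add atoms: none
Why: Iodine-catalysed oxidative cyclisation of a 2'-hydroxychalcone in DMSO (oxa-Michael closure, iodination at C3, loss of HI, reoxidation of iodide by DMSO) is the standard flavone synthesis and leaves aryl bromide and benzyl ethers untouched.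

Step 4
Reactants: 5 5,7-bis(benzyloxy)-2-[4,5-bis(benzyloxy)-2-bromophenyl]-4H-chromen-4-one
Product: 6 5,7-bis(benzyloxy)-2-[4,5-bis(benzyloxy)-2-(4,4,5,5-tetramethyl-1,3,2-dioxaborolan-2-yl)phenyl]-4H-chromen-4-one
Conditions: B2pin2, PdCl2(dppf) (5 mol%), KOAc, 1,4-dioxane, 90 °C
Reagents that add atoms: bis(pinacolato)diboron CC1(C)OB(OC1(C)C)B1OC(C)(C)C(C)(C)O1
Why: Miyaura borylation should work because the electron-poor chromone ortho to C–Br helps oxidative addition, and the weak base acetate avoids homocoupling.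

Step 5
Reactants: 7 2-iodobenzene-1,3-diol (2-iodoresorcinol)
Product: 8 2-iodo-1,3-bis[(4-methylbenzyl)oxy]benzene
Conditions: 4-methylbenzyl bromide (2.2 equiv), K2CO3, DMF, rt to 50 °C
Reagents that add atoms: 4-methylbenzyl bromide Cc1ccc(CBr)cc1
Why: This is a double Williamson ether synthesis, and the para-methyl groups leave no sterically free C–H on the protecting-group rings (needed in step 6) while the ethers stay cleavable by hydrogenolysis.

Step 6
Reactants: 8 2-iodo-1,3-bis[(4-methylbenzyl)oxy]benzene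
Product: 10 4-iodo-3,5-bis[(4-methylbenzyl)oxy]phenol, via aryl pinacol boronate 9 (not isolated)
Conditions: B2pin2, [Ir(OMe)(cod)]2 (1.5 mol%), 4,4'-di-tert-butyl-2,2'-bipyridine (3 mol%), THF, 60 °C; then 30% H2O2, aq NaOH, THF, 0 °C
Reagents that add atoms: bis(pinacolato)diboron CC1(C)OB(OC1(C)C)B1OC(C)(C)C(C)(C)O1 (boryl group of 9); hydrogen peroxide OO (phenolic oxygen of 10)
Why: Sterically governed iridium-catalysed C–H borylation should take the only C–H without an ortho substituent (C5, para to iodine), and oxidation of the boronate puts the hydroxyl exactly there (the borylation/oxidation route to 3,5-disubstituted phenols, which tolerates aryl halides).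

Step 7
Reactants: 6 5,7-bis(benzyloxy)-2-[4,5-bis(benzyloxy)-2-(4,4,5,5-tetramethyl-1,3,2-dioxaborolan-2-yl)phenyl]-4H-chromen-4-one; 10 4-iodo-3,5-bis[(4-methylbenzyl)oxy]phenol
Product: 11 5,7-bis(benzyloxy)-2-{4,5-bis(benzyloxy)-2-[4-hydroxy-2,6-bis((4-methylbenzyl)oxy)phenyl]phenyl}-4H-chromen-4-one
Conditions: Pd(OAc)2 (5 mol%), SPhos (10 mol%), K3PO4, toluene/H2O, 90 °C
Reagents that add atoms: none
Why: In this Suzuki–Miyaura coupling the iodide offsets the electron-rich character of the phenol partner in oxidative addition to zerovalent palladium, and the bulky electron-rich SPhos is the established ligand for biaryls with three ortho substituents.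

Step 8
Reactants: 12 (E)-3-[4-(benzyloxy)phenyl]prop-2-enoic acid
Product: 13 (E)-3-[4-(benzyloxy)phenyl]prop-2-enoyl chloride
Conditions: (COCl)2, DMF (cat.), CH2Cl2, 0 °C to rt; evaporate
Reagents that add atoms: oxalyl chloride O=C(Cl)C(=O)Cl
Why: Acid chloride formation through the catalytic chloroiminium species is mild, gives only volatile side products and does not touch the E-alkene or the benzyl ether.

Step 9
Reactants: 11 5,7-bis(benzyloxy)-2-{4,5-bis(benzyloxy)-2-[4-hydroxy-2,6-bis((4-methylbenzyl)oxy)phenyl]phenyl}-4H-chromen-4-one; 13 (E)-3-[4-(benzyloxy)phenyl]prop-2-enoyl chloride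
Product: 15 (2R)-2-[4-(benzyloxy)phenyl]-6-{4,5-bis(benzyloxy)-2-[5,7-bis(benzyloxy)-4-oxo-4H-chromen-2-yl]phenyl}-5,7-bis[(4-methylbenzyl)oxy]chroman-4-one, via 2'-hydroxychalcone 14 (not isolated)
Conditions: 13 (1.05 equiv), (CF3)2CHOH/CH2Cl2, 0 °C to rt; volatiles off in vacuo (toluene chase); then 1-[3,5-bis(trifluoromethyl)phenyl]-3-[(8α,9S)-6'-methoxycinchonan-9-yl]thiourea (10 mol%), toluene, 0 °C
Reagents that add atoms: none
Why: Proposed new method: the flask merges three known reaction types that have not been run together as one asymmetric annulation on an unactivated chalcone, namely the hexafluoroisopropanol-promoted Friedel–Crafts acylation of polyalkoxyarenes with acid chlorides, the one-pot Lewis-acid union of phloroglucinols with cinnamoyl chlorides to racemic flavanones, and the cinchona-thiourea oxa-Michael closure of 2'-hydroxychalcone-type acceptors (the closest known type, best developed with an extra ester at C3). Mechanism: the solvent hydrogen-bonds to the acyl chloride, the ring A carbon ortho to the free OH attacks the acyl carbon (SEAr, forms C4–C4a) and HCl leaves with the solvent, then the quinuclidine nitrogen takes the 2'-OH proton while the thiourea N–H pair binds the C4 carbonyl, O1 adds to C2 (forms O1–C2) and the enolate is protonated at C3. The one ring formed, pyranone ring C, closes in the 6-endo-trig mode. C2 is controlled only by the catalyst, which holds phenoxide and carbonyl in one chiral pocket so that O1 reaches one face of the E-alkene, and the kinetic result should last because the C5 ether twists the aroyl group of 14 out of conjugation, places the equilibrium far on the flavanone side and so makes the retro-oxa-Michael path slow at 0 °C. Site and constitution are secured by the substrate: the two C–H carbons of ring A in 11 are related by the local twofold axis, each is ortho/ortho/para to three oxygens and hence far more nucleophilic than rings D and F, the para carbon is blocked by ring F, and since only O1 is free the 8-aryl isomer cannot form. Acylation rather than attack at the β-carbon (the 4-aryl-dihydrocoumarin path) is favoured because no strong acid is present at the start to turn the cinnamoyl unit into a benzylic cation, and after acylation ring A is deactivated.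

Step 10
Reactants: 15 (2R)-2-[4-(benzyloxy)phenyl]-6-{4,5-bis(benzyloxy)-2-[5,7-bis(benzyloxy)-4-oxo-4H-chromen-2-yl]phenyl}-5,7-bis[(4-methylbenzyl)oxy]chroman-4-one
Product: 16 (2R)-6-[2-(5,7-dihydroxy-4-oxo-4H-chromen-2-yl)-4,5-dihydroxyphenyl]-5,7-dihydroxy-2-(4-hydroxyphenyl)chroman-4-one (CNP0168406.2)
Conditions: H2 (1 atm), Pd/C, THF/MeOH, rt
Reagents that add atoms: none
Why: Catalytic hydrogenolysis should cleave all seven benzylic aryl ethers under neutral conditions, in which the chromone alkene and the two carbonyls are normally retained and C2 cannot epimerise through base-induced ring opening.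

Compound list
1 | 3,4-bis(benzyloxy)benzaldehyde | O=Cc1ccc(OCc2ccccc2)c(OCc2ccccc2)c1 | starting material
2 | 4,5-bis(benzyloxy)-2-bromobenzaldehyde | O=Cc1cc(OCc2ccccc2)c(OCc2ccccc2)cc1Br | intermediate
3 | 1-[2,4-bis(benzyloxy)-6-hydroxyphenyl]ethan-1-one | CC(=O)c1c(O)cc(OCc2ccccc2)cc1OCc1ccccc1 | starting material
4 | (E)-1-[2,4-bis(benzyloxy)-6-hydroxyphenyl]-3-[4,5-bis(benzyloxy)-2-bromophenyl]prop-2-en-1-one | O=C(/C=C/c1cc(OCc2ccccc2)c(OCc2ccccc2)cc1Br)c1c(O)cc(OCc2ccccc2)cc1OCc1ccccc1 | intermediate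
5 | 5,7-bis(benzyloxy)-2-[4,5-bis(benzyloxy)-2-bromophenyl]-4H-chromen-4-one | O=c1cc(-c2cc(OCc3ccccc3)c(OCc3ccccc3)cc2Br)oc2cc(OCc3ccccc3)cc(OCc3ccccc3)c12 | intermediate
6 | 5,7-bis(benzyloxy)-2-[4,5-bis(benzyloxy)-2-(4,4,5,5-tetramethyl-1,3,2-dioxaborolan-2-yl)phenyl]-4H-chromen-4-one | O=c1cc(-c2cc(OCc3ccccc3)c(OCc3ccccc3)cc2B4OC(C)(C)C(C)(C)O4)oc5cc(OCc3ccccc3)cc(OCc3ccccc3)c15 | intermediate
7 | 2-iodobenzene-1,3-diol | Oc1cccc(O)c1I | starting material
8 | 2-iodo-1,3-bis[(4-methylbenzyl)oxy]benzene | Cc1ccc(COc2cccc(OCc3ccc(C)cc3)c2I)cc1 | intermediate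
9 | 2-{4-iodo-3,5-bis[(4-methylbenzyl)oxy]phenyl}-4,4,5,5-tetramethyl-1,3,2-dioxaborolane | Cc1ccc(COc2cc(B3OC(C)(C)C(C)(C)O3)cc(OCc3ccc(C)cc3)c2I)cc1 | intermediate
10 | 4-iodo-3,5-bis[(4-methylbenzyl)oxy]phenol | Cc1ccc(COc2cc(O)cc(OCc3ccc(C)cc3)c2I)cc1 | intermediate
11 | 5,7-bis(benzyloxy)-2-{4,5-bis(benzyloxy)-2-[4-hydroxy-2,6-bis((4-methylbenzyl)oxy)phenyl]phenyl}-4H-chromen-4-one | O=c1cc(-c2cc(OCc3ccccc3)c(OCc3ccccc3)cc2-c4c(OCc5ccc(C)cc5)cc(O)cc4OCc5ccc(C)cc5)oc6cc(OCc3ccccc3)cc(OCc3ccccc3)c16 | intermediate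
12 | (E)-3-[4-(benzyloxy)phenyl]prop-2-enoic acid | OC(=O)/C=C/c1ccc(OCc2ccccc2)cc1 | starting material
13 | (E)-3-[4-(benzyloxy)phenyl]prop-2-enoyl chloride | ClC(=O)/C=C/c1ccc(OCc2ccccc2)cc1 | intermediate
14 | 5,7-bis(benzyloxy)-2-{4,5-bis(benzyloxy)-2-[3-((E)-3-(4-(benzyloxy)phenyl)acryloyl)-4-hydroxy-2,6-bis((4-methylbenzyl)oxy)phenyl]phenyl}-4H-chromen-4-one | O=c1cc(-c2cc(OCc3ccccc3)c(OCc3ccccc3)cc2-c4c(OCc5ccc(C)cc5)c(C(=O)/C=C/c5ccc(OCc7ccccc7)cc5)c(O)cc4OCc5ccc(C)cc5)oc6cc(OCc3ccccc3)cc(OCc3ccccc3)c16 | intermediate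
15 | (2R)-2-[4-(benzyloxy)phenyl]-6-{4,5-bis(benzyloxy)-2-[5,7-bis(benzyloxy)-4-oxo-4H-chromen-2-yl]phenyl}-5,7-bis[(4-methylbenzyl)oxy]chroman-4-one | O=C1C[C@H](c2ccc(OCc3ccccc3)cc2)Oc2cc(OCc3ccc(C)cc3)c(-c3cc(OCc4ccccc4)c(OCc4ccccc4)cc3-c3cc(=O)c4c(OCc5ccccc5)cc(OCc5ccccc5)cc4o3)c(OCc3ccc(C)cc3)c21 | intermediate
16 | (2R)-6-[2-(5,7-dihydroxy-4-oxo-4H-chromen-2-yl)-4,5-dihydroxyphenyl]-5,7-dihydroxy-2-(4-hydroxyphenyl)chroman-4-one | O=C1C[C@H](c2ccc(O)cc2)Oc2cc(O)c(-c3cc(O)c(O)cc3-c3cc(=O)c4c(O)cc(O)cc4o3)c(O)c21 | target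

Total step count: 10. Longest linear sequence: 7 steps (1, 2, 3, 4, 7, 9, 10).

Steps most likely to fail

1. Step 9 (Proposed new method).
- What may go wrong: closure of the unactivated chalcone may be slow and poorly face-selective, and retro-oxa-Michael opening may erode the selectivity that is reached.
- Fallback (known chemistry), from 11 and 13 back to 15: the acylation stage is run as in step 9 and the ring is closed without control (NaOAc, EtOH/THF, reflux) to give the racemic flavanone F1.
- Dynamic kinetic resolution by asymmetric transfer hydrogenation follows (RuCl[(R,R)-TsDPEN](p-cymene), HCO2H/DBU, MeCN, 40 °C). Base-induced ring opening and reclosure racemises C2 while the 2R ketone is reduced faster, which should give the cis-(2R,4R)-flavan-4-ol F2.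
- Dess–Martin periodinane (NaHCO3, CH2Cl2, 0 °C) restores the ketone and returns to 15. Scalemic 15 from step 9 can be fed into the same sequence.

2. Step 7.
- What may go wrong: transmetalation at a boronate flanked by the chromone may be slow, and protodeboronation under aqueous base together with sluggish oxidative addition into the phenoxide form of 10 may consume both partners.
- Fallback, from 10 and 5 back to 11: the metal is moved to ring A and water is excluded. Silylation of 10 (TBSCl, imidazole, DMF) gives the silyl ether F3.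
- Iodine–magnesium exchange and transmetalation (iPrMgCl·LiCl, THF, −20 °C; ZnCl2) give the arylzinc chloride F4.
- Negishi coupling with bromide 5 (Pd(OAc)2, SPhos, THF, 60 °C) gives the silyl-protected biaryl F5, and Bu4NF/AcOH (THF, 0 °C) frees 11.

3. Step 10.
- What may go wrong: saturation of the chromone alkene, or hydrogenolysis of the benzylic C2–O1 bond, may set in before the two hindered ethers next to the biaryl bond are cleaved.
- Fallback, from 15 directly to 16: non-reductive Lewis-acid debenzylation with a cation scavenger (BCl3, pentamethylbenzene, CH2Cl2, −78 °C, quench with MeOH at low temperature). This makes no new compound (F0).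

Further compounds
F1 | step 9 | racemic 2-[4-(benzyloxy)phenyl]-6-{4,5-bis(benzyloxy)-2-[5,7-bis(benzyloxy)-4-oxo-4H-chromen-2-yl]phenyl}-5,7-bis[(4-methylbenzyl)oxy]chroman-4-one | O=C1CC(c2ccc(OCc3ccccc3)cc2)Oc2cc(OCc3ccc(C)cc3)c(-c3cc(OCc4ccccc4)c(OCc4ccccc4)cc3-c3cc(=O)c4c(OCc5ccccc5)cc(OCc5ccccc5)cc4o3)c(OCc3ccc(C)cc3)c21
F2 | step 9 | 5,7-bis(benzyloxy)-2-{4,5-bis(benzyloxy)-2-[(2R,4R)-2-(4-(benzyloxy)phenyl)-4-hydroxy-5,7-bis((4-methylbenzyl)oxy)chroman-6-yl]phenyl}-4H-chromen-4-one | O[C@@H]1C[C@H](c2ccc(OCc3ccccc3)cc2)Oc2cc(OCc3ccc(C)cc3)c(-c3cc(OCc4ccccc4)c(OCc4ccccc4)cc3-c3cc(=O)c4c(OCc5ccccc5)cc(OCc5ccccc5)cc4o3)c(OCc3ccc(C)cc3)c21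
F3 | step 7 | tert-butyl{4-iodo-3,5-bis[(4-methylbenzyl)oxy]phenoxy}dimethylsilane | Cc1ccc(COc2cc(O[Si](C)(C)C(C)(C)C)cc(OCc3ccc(C)cc3)c2I)cc1
F4 | step 7 | {4-[(tert-butyldimethylsilyl)oxy]-2,6-bis[(4-methylbenzyl)oxy]phenyl}zinc chloride | Cc1ccc(COc2cc(O[Si](C)(C)C(C)(C)C)cc(OCc3ccc(C)cc3)c2[Zn]Cl)cc1
F5 | step 7 | 5,7-bis(benzyloxy)-2-{4,5-bis(benzyloxy)-2-[4-((tert-butyldimethylsilyl)oxy)-2,6-bis((4-methylbenzyl)oxy)phenyl]phenyl}-4H-chromen-4-one | O=c1cc(-c2cc(OCc3ccccc3)c(OCc3ccccc3)cc2-c4c(OCc5ccc(C)cc5)cc(O[Si](C)(C)C(C)(C)C)cc4OCc5ccc(C)cc5)oc6cc(OCc3ccccc3)cc(OCc3ccccc3)c16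
F0 | step 10 | none | none
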